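The readings are simulated for substances that don't exist.

I began with the easy step, a balance: if one E goes with each Q, as I assumed from the amber readings, Q is the limiting reagent wherever E is charged beyond it.

| flask | Q | E | remark | time |
|---|---|---|---|---|
| amber | 0.50 M | 0.89 M | run made earlier |  |
| oak | 0.50 M | 0.750 M |  | 10 d |
| cedar | 0.50 M | 1.50 M |  | 10 d |
| larch | 0.50 M | 3.00 M |  | 10 d |

amber run (percent of the Q charged)

| time / d | Q / % | D / % |
|---|---|---|
| 0.417 | 79.2 | 14.3 |
| 0.833 | 64.2 | 20.4 |
| 1.25 | 51.7 | 23.5 |
| 2.50 | 29.1 | 21.0 |
| 5.00 | 12.9 | 15.5 |

(standard deviation of a reading: 0.5 percentage points)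

- a reading or a percentage of D counts all its forms, free or not

- part of the Q that has reacted at the end, oak
- part of the Q that has reacted at the end, cedar
- part of the Q that has reacted at the end, larch
- what raising the concentration of E from its lowest to its highest value here does to the part of the Q that has reacted (changes below 5 percentage points count as none) (it falls / no change / it rises)

Oak looks nearly the same as amber, with 84.3% of amber's E, so I reckoned both in fractions of the Q charge. Oak has a spare of 0.500, the spare being the E charged beyond the Q as a fraction of the Q charge, and amber has 0.780. With a spare s above zero, the balance allows Q to fall towards zero in either flask, so I asked how fast each approaches that end. If q is the fraction of Q left, free E is s + q, and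

dq/dt = −κ·q·(s + q)

ln[(s + q)/(q·(1 + s))] = κ·s·t

Amber's last reading gave κ = 0.353 /d, but its reading at 0.417 d gave 0.335 /d and its reading at 2.50 d gave 0.373 /d, so this form did not give one constant along the run, and I carried the last reading's κ as a working estimate. Once q is small against s, Q falls pseudo-first-order with constant κ·s, which is 0.275 /d in amber and 0.176 /d in oak. The cut in E falls on the spare, so oak's tail keeps 64.0% of amber's, less than its share of the charge. My reckoning at the asked time:

oak: κ·s·t = 1.76, Q left 6.45%

cedar: s = 2.00, κ·s·t = 7.06, Q left 0.0573%

larch: s = 5.00, κ·s·t = 17.6

The forecast said 93.5% (from 89% to 97%) for oak, 99.9% for cedar, 100% for larch, and for the trend it rises, with “about one E used per Q”.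

The flasks gave 91.7% for oak, 99.9% for cedar and >99.9% for larch, and from oak to larch it rises, by 8.3 percentage points, because of the difference in the concentration of E: without that difference larch stood at 91.7% instead of >99.9%.

    Q + D → L (k = 0.00109 /M/min)
    D → X (k = 1.41 × 10⁻⁴ /min)
    Q + E → Z + D (k = 4.12 × 10⁻⁴ /M/min)
    G ⇌ D, rate k4*(cs4 - [D]) while solid is left; crystals form when [D] > cs4 (solubility = 0.150 M, k = 0.0149 /min)
    E + Z ⇌ J, settled at all times (K = 5720 /M)

One E per Q would have left oak 0.583 of free E at the end, in units of the Q charge, but it held less, 0.282. Part of the reason is that E joins Z to form J: with that joining taken away, oak goes from 91.7% to 98.2% reacted. A neighbour of cedar charged with 0.38 M of E has a spare of −0.240, below zero, and it ended with 39% of its Q unreacted and 4.3% of its E free.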